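**Strategy**

Ring C of the flavanone half is cut at O1–C2 and C3–C4. O1, C8a, C4a and C4 then belong to an o-quinone methide of the phloroglucinol ring A, and the two adjacent aryl-bearing carbons C2 and C3 to an E-1,2-diarylethene. A single chiral-phosphoric-acid-catalysed inverse-demand hetero-Diels–Alder reaction forms both bonds, closes ring C and sets the trans C2/C3 stereocentres. Its precursors are a benzyl-protected 2-(hydroxymethyl)phenol and a stilbene that already carries the benzylated flavone on ring D and a free 4-hydroxyphenyl group. Afterwards C4 is oxidised to the ketone and one neutral hydrogenolysis frees all six phenols.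

Key step: step 7

Remark (ring labels): ring A is the phloroglucinol ring of the flavanone, ring B the 4-hydroxyphenyl group on C2, ring C the pyranone ring, ring D the benzene ring that joins C3 to the chromone; the target is 2,3-trans with the (2R,3S) configuration.

Remark (protecting groups): every phenol except the one needed free in step 7 is carried as a benzyl ether, because methyl ethers would require BBr3 at the end, which can open ring C of a flavanone and erode C2; the ketone 1-[2,4-bis(benzyloxy)-6-hydroxyphenyl]ethanone is taken as a purchasable compound.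

Remark (assumption): the sense of induction of the phosphoric acid with this pair of partners cannot be predicted with certainty; the (R)-acid is written, and its mirror image is to be used if the (2S,3R) flavan proves to be favoured.

**Route**

Step 1
Reactants: 1 2,4,6-trihydroxybenzaldehyde
Product: 2 2,4-bis(benzyloxy)-6-hydroxybenzaldehyde
Conditions: BnBr (2.0 equiv), K2CO3, DMF, 0 °C to rt
Reagents that add atoms: benzyl bromide, BrCc1ccccc1
Why: Williamson ether synthesis in which the para hydroxyl and one ortho hydroxyl are alkylated, while the last ortho hydroxyl, hydrogen-bonded to the aldehyde, is the least nucleophilic and should stay free with two equivalents of halide.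

Step 2
Reactants: 2 2,4-bis(benzyloxy)-6-hydroxybenzaldehyde
Product: 3 3,5-bis(benzyloxy)-2-(hydroxymethyl)phenol
Conditions: NaBH4 (1.0 equiv), THF–MeOH, 0 °C; pH 7 buffer work-up; used at once, no chromatography on silica
Reagents that add atoms: none
Why: Borohydride reduction of a salicylaldehyde to the saligenin-type alcohol, where a cold, brief reaction and a neutral work-up should prevent premature ionisation of this very electron-rich benzylic alcohol.

Step 3
Reactants: 4 4-hydroxy-3-iodobenzaldehyde
Product: 5 4-(benzyloxy)-3-iodobenzaldehyde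
Conditions: BnBr, K2CO3, DMF, rt
Reagents that add atoms: benzyl bromide, BrCc1ccccc1
Why: Williamson ether synthesis on an acidic phenol, to which the aldehyde and the aryl iodide are inert.

Step 4
Reactants: 5 4-(benzyloxy)-3-iodobenzaldehyde; 6 1-[2,4-bis(benzyloxy)-6-hydroxyphenyl]ethanone
Product: 7 (E)-1-[2,4-bis(benzyloxy)-6-hydroxyphenyl]-3-[4-(benzyloxy)-3-iodophenyl]prop-2-en-1-one
Conditions: KOH (50% aq.), EtOH–THF, rt
Reagents that add atoms: none
Why: Claisen–Schmidt condensation (crossed aldol addition of the methyl ketone enolate to a non-enolisable aldehyde, then E1cB dehydration), which should give the conjugated E-chalcone.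

Step 5
Reactants: 7 (E)-1-[2,4-bis(benzyloxy)-6-hydroxyphenyl]-3-[4-(benzyloxy)-3-iodophenyl]prop-2-en-1-one
Product: 8 5,7-bis(benzyloxy)-2-[4-(benzyloxy)-3-iodophenyl]-4H-chromen-4-one
Conditions: I2 (10 mol%), DMSO, 130 °C
Reagents that add atoms: none
Why: Iodine-catalysed oxidative cyclisation of a 2'-hydroxychalcone (oxa-Michael closure, then dehydrogenation with DMSO as terminal oxidant), a standard flavone synthesis that leaves aryl iodide and benzyl ethers untouched.

Step 6
Reactants: 8 5,7-bis(benzyloxy)-2-[4-(benzyloxy)-3-iodophenyl]-4H-chromen-4-one; 9 4-acetoxystyrene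
Product: 11 5,7-bis(benzyloxy)-2-{4-(benzyloxy)-3-[(E)-2-(4-hydroxyphenyl)ethenyl]phenyl}-4H-chromen-4-one, via acetylated stilbene 10 (not isolated)
Conditions: Pd(OAc)2 (5 mol%), P(o-tol)3 (10 mol%), Et3N, DMF, 100 °C; then K2CO3, MeOH, rt
Reagents that add atoms: none
Why: Mizoroki–Heck reaction (oxidative addition of the aryl iodide to zerovalent palladium, syn carbopalladation at the terminal alkene carbon and syn β-hydride elimination) should give the E-stilbene, and methanolysis of the aryl acetate then frees the phenol needed in step 7.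

Step 7
Reactants: 3 3,5-bis(benzyloxy)-2-(hydroxymethyl)phenol; 11 5,7-bis(benzyloxy)-2-{4-(benzyloxy)-3-[(E)-2-(4-hydroxyphenyl)ethenyl]phenyl}-4H-chromen-4-one
Product: 13 5,7-bis(benzyloxy)-2-{4-(benzyloxy)-3-[(2R,3S)-5,7-bis(benzyloxy)-2-(4-hydroxyphenyl)-3,4-dihydro-2H-chromen-3-yl]phenyl}-4H-chromen-4-one, via o-quinone methide 12 (not isolated)
Conditions: (R)-TRIP [(R)-3,3'-bis(2,4,6-triisopropylphenyl)-1,1'-binaphthyl-2,2'-diyl hydrogen phosphate] (10 mol%), 4 Å molecular sieves, CH2Cl2, 0 °C to rt; 3 (1.5 equiv) added slowly as a solution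
Reagents that add atoms: none
Why: The phosphoric acid ionises the benzylic alcohol of 3 to the o-quinone methide 12 and can hold it by a hydrogen bond to the methide oxygen while its phosphoryl oxygen accepts a hydrogen bond from the 4-hydroxyl of 11. The alkene carbon that bears ring D then attacks the methide CH2 (C3–C4) and the charge building up on the 4-hydroxybenzylic carbon is quenched by the methide oxygen (O1–C2), an asynchronous inverse-demand hetero-Diels–Alder reaction whose closest known type is the phosphoric-acid-catalysed [4+2] addition of in situ o-quinone methides to hydroxystyrenes. Ring C closes as the six-membered ring of this [4+2] cycloaddition, which in the stepwise limit is a 6-exo-trig attack of the ring A oxygen on the p-quinone-methide-like carbon. C2 and C3 are created together: their trans relation comes from suprafacial addition across the E-alkene, and their absolute configuration (2R,3S) from the alkene face left open in the chiral pocket of the catalyst that binds both partners. The step needs regioselectivity, secured by the free para-hydroxyl that makes its own benzylic carbon the cation-stabilising terminus, whereas the ether oxygen of ring D is drained by the chromone para to it. It also needs the methide to add to the alkene faster than to electron-rich arenes, which slow addition of 3 at low temperature should secure.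

Step 8
Reactants: 13 5,7-bis(benzyloxy)-2-{4-(benzyloxy)-3-[(2R,3S)-5,7-bis(benzyloxy)-2-(4-hydroxyphenyl)-3,4-dihydro-2H-chromen-3-yl]phenyl}-4H-chromen-4-one
Product: 14 benzyl 4-[(2R,3S)-5,7-bis(benzyloxy)-3-{2-(benzyloxy)-5-[5,7-bis(benzyloxy)-4-oxo-4H-chromen-2-yl]phenyl}-3,4-dihydro-2H-chromen-2-yl]phenyl carbonate
Conditions: CbzCl (1.2 equiv), Et3N, DMAP (cat.), CH2Cl2, 0 °C
Reagents that add atoms: benzyl chloroformate, O=C(Cl)OCc1ccccc1
Why: DMAP-catalysed O-acylation of the only free phenol with a chloroformate gives an aryl benzyl carbonate, an electron-withdrawing group that should block quinone methide formation from ring B, deactivate C2–H towards hydride abstraction in step 9 and leave in the final hydrogenolysis.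

Step 9
Reactants: 14 benzyl 4-[(2R,3S)-5,7-bis(benzyloxy)-3-{2-(benzyloxy)-5-[5,7-bis(benzyloxy)-4-oxo-4H-chromen-2-yl]phenyl}-3,4-dihydro-2H-chromen-2-yl]phenyl carbonate
Product: 15 benzyl 4-[(2R,3R)-5,7-bis(benzyloxy)-3-{2-(benzyloxy)-5-[5,7-bis(benzyloxy)-4-oxo-4H-chromen-2-yl]phenyl}-4-hydroxy-3,4-dihydro-2H-chromen-2-yl]phenyl carbonate (mixture of C4 epimers; C2 and C3 arranged in space as in 14, the C3 descriptor changing only through the priority rules)
Conditions: DDQ (1.2 equiv), CH2Cl2–H2O (10:1), 0 °C to rt
Reagents that add atoms: water, O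
Why: Benzylic oxidation by hydride abstraction with DDQ, selective for C4–H because the resulting cation is stabilised by three oxygen donors of ring A (O1 and the 5-benzyloxy group ortho, the 7-benzyloxy group para) and is trapped by water, as established for benzylated 5,7-dioxygenated flavans; C2 and C3 are not touched and the C4 configuration is irrelevant.

Step 10
Reactants: 15 benzyl 4-[(2R,3R)-5,7-bis(benzyloxy)-3-{2-(benzyloxy)-5-[5,7-bis(benzyloxy)-4-oxo-4H-chromen-2-yl]phenyl}-4-hydroxy-3,4-dihydro-2H-chromen-2-yl]phenyl carbonate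
Product: 16 benzyl 4-[(2R,3S)-5,7-bis(benzyloxy)-3-{2-(benzyloxy)-5-[5,7-bis(benzyloxy)-4-oxo-4H-chromen-2-yl]phenyl}-4-oxo-3,4-dihydro-2H-chromen-2-yl]phenyl carbonate
Conditions: Dess–Martin periodinane (1.3 equiv), CH2Cl2, rt
Reagents that add atoms: none
Why: Dess–Martin oxidation of a secondary benzylic alcohol to the aryl ketone under base-free conditions, so that no retro-oxa-Michael opening endangers C2, while C3, now enolisable, should rest in the thermodynamically preferred 2,3-trans (diequatorial) arrangement that the target has.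

Step 11
Reactants: 16 benzyl 4-[(2R,3S)-5,7-bis(benzyloxy)-3-{2-(benzyloxy)-5-[5,7-bis(benzyloxy)-4-oxo-4H-chromen-2-yl]phenyl}-4-oxo-3,4-dihydro-2H-chromen-2-yl]phenyl carbonate
Product: 17 (2R,3S)-3-[5-(5,7-dihydroxy-4-oxo-4H-chromen-2-yl)-2-hydroxyphenyl]-5,7-dihydroxy-2-(4-hydroxyphenyl)-2,3-dihydro-4H-chromen-4-one (CNP0324936.1)
Conditions: H2 (1 atm), 10% Pd/C, THF–MeOH, rt; stopped as soon as debenzylation is complete
Reagents that add atoms: none
Why: Catalytic hydrogenolysis should cleave the five aryl benzyl ethers and the benzyl carbonate (which then loses CO2) under neutral conditions that neither open ring C nor epimerise C2 or C3, while the chromone double bond and the two aryl ketones are reduced far more slowly.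

**Compound list**

1 | 2,4,6-trihydroxybenzaldehyde | O=Cc1c(O)cc(O)cc1O | starting material
2 | 2,4-bis(benzyloxy)-6-hydroxybenzaldehyde | O=Cc1c(O)cc(OCc2ccccc2)cc1OCc1ccccc1 | intermediate
3 | 3,5-bis(benzyloxy)-2-(hydroxymethyl)phenol | OCc1c(O)cc(OCc2ccccc2)cc1OCc1ccccc1 | intermediate
4 | 4-hydroxy-3-iodobenzaldehyde | O=Cc1ccc(O)c(I)c1 | starting material
5 | 4-(benzyloxy)-3-iodobenzaldehyde | O=Cc1ccc(OCc2ccccc2)c(I)c1 | intermediate
6 | 1-[2,4-bis(benzyloxy)-6-hydroxyphenyl]ethanone | CC(=O)c1c(O)cc(OCc2ccccc2)cc1OCc1ccccc1 | starting material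
7 | (E)-1-[2,4-bis(benzyloxy)-6-hydroxyphenyl]-3-[4-(benzyloxy)-3-iodophenyl]prop-2-en-1-one | O=C(/C=C/c1ccc(OCc2ccccc2)c(I)c1)c1c(O)cc(OCc2ccccc2)cc1OCc1ccccc1 | intermediate
8 | 5,7-bis(benzyloxy)-2-[4-(benzyloxy)-3-iodophenyl]-4H-chromen-4-one | O=c1cc(-c2ccc(OCc3ccccc3)c(I)c2)oc2cc(OCc3ccccc3)cc(OCc3ccccc3)c12 | intermediate
9 | 4-acetoxystyrene (4-ethenylphenyl acetate) | CC(=O)Oc1ccc(C=C)cc1 | starting material
10 | 4-[(E)-2-{2-(benzyloxy)-5-[5,7-bis(benzyloxy)-4-oxo-4H-chromen-2-yl]phenyl}ethenyl]phenyl acetate (not isolated) | CC(=O)Oc1ccc(/C=C/c2cc(-c3cc(=O)c4c(OCc5ccccc5)cc(OCc5ccccc5)cc4o3)ccc2OCc2ccccc2)cc1 | intermediate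
11 | 5,7-bis(benzyloxy)-2-{4-(benzyloxy)-3-[(E)-2-(4-hydroxyphenyl)ethenyl]phenyl}-4H-chromen-4-one | Oc1ccc(/C=C/c2cc(-c3cc(=O)c4c(OCc5ccccc5)cc(OCc5ccccc5)cc4o3)ccc2OCc2ccccc2)cc1 | intermediate
12 | 3,5-bis(benzyloxy)-6-methylidenecyclohexa-2,4-dien-1-one (o-quinone methide, not isolated) | C=C1C(=O)C=C(OCc2ccccc2)C=C1OCc1ccccc1 | intermediate
13 | 5,7-bis(benzyloxy)-2-{4-(benzyloxy)-3-[(2R,3S)-5,7-bis(benzyloxy)-2-(4-hydroxyphenyl)-3,4-dihydro-2H-chromen-3-yl]phenyl}-4H-chromen-4-one | C1c2c(OCc3ccccc3)cc(OCc3ccccc3)cc2O[C@@H](c2ccc(O)cc2)[C@@H]1c1cc(-c2cc(=O)c3c(OCc4ccccc4)cc(OCc4ccccc4)cc3o2)ccc1OCc1ccccc1 | intermediate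
14 | benzyl 4-[(2R,3S)-5,7-bis(benzyloxy)-3-{2-(benzyloxy)-5-[5,7-bis(benzyloxy)-4-oxo-4H-chromen-2-yl]phenyl}-3,4-dihydro-2H-chromen-2-yl]phenyl carbonate | C1c2c(OCc3ccccc3)cc(OCc3ccccc3)cc2O[C@@H](c2ccc(OC(=O)OCc3ccccc3)cc2)[C@@H]1c1cc(-c2cc(=O)c3c(OCc4ccccc4)cc(OCc4ccccc4)cc3o2)ccc1OCc1ccccc1 | intermediate
15 | benzyl 4-[(2R,3R)-5,7-bis(benzyloxy)-3-{2-(benzyloxy)-5-[5,7-bis(benzyloxy)-4-oxo-4H-chromen-2-yl]phenyl}-4-hydroxy-3,4-dihydro-2H-chromen-2-yl]phenyl carbonate, C4 epimers | OC1c2c(OCc3ccccc3)cc(OCc3ccccc3)cc2O[C@@H](c2ccc(OC(=O)OCc3ccccc3)cc2)[C@@H]1c1cc(-c2cc(=O)c3c(OCc4ccccc4)cc(OCc4ccccc4)cc3o2)ccc1OCc1ccccc1 | intermediate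
16 | benzyl 4-[(2R,3S)-5,7-bis(benzyloxy)-3-{2-(benzyloxy)-5-[5,7-bis(benzyloxy)-4-oxo-4H-chromen-2-yl]phenyl}-4-oxo-3,4-dihydro-2H-chromen-2-yl]phenyl carbonate | O=C1c2c(OCc3ccccc3)cc(OCc3ccccc3)cc2O[C@@H](c2ccc(OC(=O)OCc3ccccc3)cc2)[C@@H]1c1cc(-c2cc(=O)c3c(OCc4ccccc4)cc(OCc4ccccc4)cc3o2)ccc1OCc1ccccc1 | intermediate
17 | (2R,3S)-3-[5-(5,7-dihydroxy-4-oxo-4H-chromen-2-yl)-2-hydroxyphenyl]-5,7-dihydroxy-2-(4-hydroxyphenyl)-2,3-dihydro-4H-chromen-4-one | O=C1c2c(O)cc(O)cc2O[C@@H](c2ccc(O)cc2)[C@@H]1c1cc(-c2cc(=O)c3c(O)cc(O)cc3o2)ccc1O | target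

**Step count and risks**

Total step count: 11.
Longest linear sequence: 9 steps (steps 3 to 11, from 4 to 17); the other branch (steps 1 and 2) joins at step 7.

Steps most likely to fail:

1. Step 7. What may go wrong:
   - the electron-rich methide may condense with itself, or alkylate the free phenol ring or ring A of the product, faster than it adds to the hindered 1,2-disubstituted alkene;
   - facial discrimination may be weak, because the methide carbon is unsubstituted and the hydroxyl handle sits para to the alkene.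

   The fallback sets out from 3 and 11. The cycloaddition is run without asymmetric induction, with achiral diphenyl phosphate (20 mol%) in toluene at 40 °C and syringe-pump addition of 3, an acid-promoted o-quinone methide/styrene cycloaddition of established type. It should give the racemic trans flavan F1. The enantiomers are then separated by preparative chromatography on a chiral stationary phase, and the (2R,3S) enantiomer is 13, where the route is rejoined.

2. Step 9. What may go wrong: the C4 cation may lose the C3 proton to give the flav-3-ene, which DDQ would oxidise on to a benzopyrylium ion and so destroy C2. This is likely if capture by water across the phase boundary is slow.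

   The fallback sets out from 14. DDQ in homogeneous CH2Cl2–MeOH, the well-established C4 alkoxylation of benzylated flavans, should give the 4-methoxy ether F2 (C4 epimers). A second treatment with DDQ in wet CH2Cl2 removes the remaining C4 hydride, as in the oxidative cleavage of a p-methoxybenzyl-type ether, and hydrolysis of the oxocarbenium ion should give the ketone directly. Steps 9 and 10 are both replaced and the route is rejoined at 16.

3. Step 11. What may go wrong: over-reduction before the last benzyl group has left, by saturation of the chromone C2=C3 bond of the flavone half or by hydrogenolytic cleavage of the benzylic C2–O1 bond of ring C.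

   The fallback sets out from 16 and replaces reductive cleavage by Lewis-acid benzyl transfer. BCl3 with pentamethylbenzene as benzyl cation scavenger in CH2Cl2 at −78 °C should remove the five benzyl ethers and the benzyl carbonate (with loss of CO2 on work-up) without any hydrogen source. It arrives directly at the target 17; no further compound is made on the way (F0).

Further compounds
F1 | step 7 | racemic trans flavan, the 1:1 mixture of 13 and its (2S,3R) enantiomer | C1c2c(OCc3ccccc3)cc(OCc3ccccc3)cc2O[C@@H](c2ccc(O)cc2)[C@@H]1c1cc(-c2cc(=O)c3c(OCc4ccccc4)cc(OCc4ccccc4)cc3o2)ccc1OCc1ccccc1.C1c2c(OCc3ccccc3)cc(OCc3ccccc3)cc2O[C@H](c2ccc(O)cc2)[C@H]1c1cc(-c2cc(=O)c3c(OCc4ccccc4)cc(OCc4ccccc4)cc3o2)ccc1OCc1ccccc1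
F2 | step 9 | 4-methoxy ether of 14 (C4 epimers, C2 and C3 as in 14) | COC1c2c(OCc3ccccc3)cc(OCc3ccccc3)cc2O[C@@H](c2ccc(OC(=O)OCc3ccccc3)cc2)[C@@H]1c1cc(-c2cc(=O)c3c(OCc4ccccc4)cc(OCc4ccccc4)cc3o2)ccc1OCc1ccccc1
F0 | step 11 | none | none
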